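**Retrosynthetic overview**

1. The enol ester comes from a stereoretentive copper-catalysed C–O coupling of (E)-alkenyltrifluoroborate 29 with 3-methylbut-2-enoic acid; the boronate comes from cross-metathesis of a C16 vinyl group, and the acetonyl group from a methallyl group.
2. The trans C16/C4 side chains come from adding vinyl and then H to the same (exo) face of α-methallyl enone 18, itself made by Stille coupling of α-bromo enone 16.
3. The seven-membered ring is not made by a [4+3] cycloaddition or a ring closure: it is grown by dibromocarbene one-carbon ring expansion of the bicyclo[3.3.1]nonanone 10, which also delivers the bromo enone handle.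
4. The cyclohexane and the tetrahydropyran are formed together by a Lewis-acid cation–olefin/oxygen-capture cascade on Morita–Baylis–Hillman adduct 9 (C15, C10 and C6 relayed from C13).
5. C13 is the only centre set by a chiral reagent (Cu-catalysed asymmetric conjugate addition). Ring order: six-membered carbocycle A (bought) → cyclohexane + pyran in one step → ring A expanded to the cycloheptenone.

Assumption: locants C1–C18 are those of the target SMILES read from the left (C2 and C5 carbonyls, C4 and C16 side-chain carbons, C7 = OCH2, O8, C9 = CMe2, C13 = C–CH3, C17=C18 enol alkene); L* = enantiopure 1-mesityl-3-(1-hydroxy-4-methylpentan-2-yl)-4,5-dihydroimidazolium hexafluorophosphate, the antipode that gives (R)-5 being used (both are accessible); the roughly 90% ee of step 1 is raised to >99% by recrystallising 10 or 16; tributyl(2-methylallyl)stannane is taken as purchasable.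

**Step 1**
Reactants: 1 3-methylcyclohex-2-en-1-one; 2 5-bromo-2-methylpent-2-ene
Product: 5 (R)-3-methyl-3-(4-methylpent-3-en-1-yl)cyclohexan-1-one, via Grignard reagent 3 (not isolated), via magnesium enolate 4 (not isolated)
Conditions: 2, Mg, Et2O, rt; then 1, Cu(OTf)2 (3 mol %), L* (4 mol %), Et2O, −30 °C; 1 M HCl
Reagents that add atoms: 5-bromo-2-methylpent-2-ene (CC(C)=CCCBr)
Why: Copper-catalysed asymmetric conjugate addition of a primary alkyl Grignard reagent to a β-methyl cyclohexenone, in which the chiral NHC–copper complex selects the enone face and sets the all-carbon quaternary centre C13 (R in 5, the future 13S).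

**Step 2**
Reactants: 5 (R)-3-methyl-3-(4-methylpent-3-en-1-yl)cyclohexan-1-one
Product: 7 (S)-5-methyl-5-(4-methylpent-3-en-1-yl)cyclohex-2-en-1-one, via lithium enolate 6 (not isolated)
Conditions: LiN(iPr)2 (1.1 equiv), THF, −78 °C; then PhS(Cl)=N-t-Bu (1.2 equiv), −78 °C
Reagents that add atoms: none
Why: Kinetic deprotonation takes the CH2 remote from the quaternary carbon (the regioisomeric enolate has no β-hydrogen and cannot give an enone) and the enolate is dehydrogenated by the sulfinimidoyl chloride (Mukaiyama dehydrogenation, S-alkylation then syn-elimination); no stereocentre is formed and the R→S change is only a priority change.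

**Step 3**
Reactants: 7 (S)-5-methyl-5-(4-methylpent-3-en-1-yl)cyclohex-2-en-1-one; 8 formaldehyde
Product: 9 (S)-2-(hydroxymethyl)-5-methyl-5-(4-methylpent-3-en-1-yl)cyclohex-2-en-1-one
Conditions: 37% aq. HCHO (3 equiv), DMAP (0.3 equiv), THF–H2O, rt
Reagents that add atoms: formaldehyde (C=O)
Why: Morita–Baylis–Hillman reaction of a cyclohexenone (DMAP adds reversibly to the β-carbon, the enolate is hydroxymethylated and DMAP is expelled); no stereocentre is formed.

**Step 4**
Reactants: 9 (S)-2-(hydroxymethyl)-5-methyl-5-(4-methylpent-3-en-1-yl)cyclohex-2-en-1-one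
Product: 10 (6S,10R,13S,15S)-tricyclic ketone [cyclohexanone C5(=O)/C6/C15/C14/C13/C16 bridged by C10–C11–C12 and carrying the 2,2-dimethyltetrahydropyran C6–C7–O8–C9–C10–C15; 13-methyl]
Conditions: BF3·OEt2 (0.3 equiv), CH2Cl2, −78 → −20 °C
Reagents that add atoms: none
Why: Proposed new method: BF3 activates the enone and the trisubstituted alkene (C10) adds to the β-carbon C15 through a chair transition state that the tether can reach on one face only (sets C15) with the developing CMe2 cation equatorial (sets C10), the cation is captured by the hydroxyl group to close the pyran, and the enol is protonated to the only accessible cis ring fusion (sets C6); the closest known reactions are Lewis-acid cation–olefin (Prins-type) cyclisations onto enones and the intramolecular oxadiene hetero-Diels–Alder reaction that gives the same ring pattern.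

**Step 5**
Reactants: 10 (6S,10R,13S,15S)-tricyclic ketone; 11 chlorotrimethylsilane
Product: 13 (6S,10R,13S,15S)-C5=C16 trimethylsilyl enol ether of 10, via lithium enolate 12 (not isolated)
Conditions: LiN(iPr)2 (1.2 equiv), Me3SiCl (in situ quench), THF, −78 °C
Reagents that add atoms: chlorotrimethylsilane (C[Si](C)(C)Cl)
Why: Kinetic enolisation with in situ silylation removes a proton from the C16 methylene in preference to the C6 methine (which would also risk β-alkoxide elimination), fixing the regiochemistry of the coming ring expansion; no stereocentre is touched.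

**Step 6**
Reactants: 13 (6S,10R,13S,15S)-C5=C16 trimethylsilyl enol ether; 14 bromoform
Product: 16 (6S,10R,13S,15S)-α-bromo enone [ring-expanded tricycle with C5(=O)–C4(Br)=C16H; the target core without side chains], via dibromocyclopropane 15 (not isolated)
Conditions: CHBr3 (1.5 equiv), KOtBu (1.6 equiv), pentane, −20 °C → rt; then MeOH, Et3N, 50 °C
Reagents that add atoms: bromoform (BrC(Br)Br)
Why: Dibromocarbene cyclopropanates the electron-rich enol ether (the only alkene left) and the 1-siloxy-2,2-dibromocyclopropane opens electrocyclically with loss of bromide and silyl (dihalocarbene one-carbon ring expansion), inserting C4 between C5 and C16 to give the bicyclo[4.3.1]decenone as its α-bromo enone; both cyclopropane centres are destroyed.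

**Step 7**
Reactants: 16 (6S,10R,13S,15S)-α-bromo enone; 17 tributyl(2-methylallyl)stannane
Product: 18 (6S,10R,13S,15S)-4-(2-methylallyl) enone [C5(=O)–C4(CH2C(CH3)=CH2)=C16H]
Conditions: 17 (1.5 equiv), Pd2(dba)3 (2.5 mol %), AsPh3 (10 mol %), CuI (10 mol %), DMF, 45 °C
Reagents that add atoms: tributyl(2-methylallyl)stannane (CCCC[Sn](CCCC)(CCCC)CC(C)=C)
Why: Stille coupling, in which zerovalent palladium inserts into the activated C–Br bond of the α-bromo enone and the methallyl group (a masked acetonyl group) is transferred from tin under neutral conditions; no stereocentre is formed.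

**Step 8**
Reactants: 18 (6S,10R,13S,15S)-4-(2-methylallyl) enone; 19 vinylmagnesium bromide; 11 chlorotrimethylsilane
Product: 21 (4S,6S,10R,13S,15S,16S)-4-(2-methylallyl)-16-vinyl ketone, via silyl enol ether 20 (not isolated)
Conditions: CH2=CHMgBr (3 equiv), CuBr·SMe2 (0.3 equiv), Me3SiCl (4 equiv), THF, −78 → −40 °C; then 1 M HCl–THF, −40 → 0 °C
Reagents that add atoms: vinylmagnesium bromide (C=C[Mg]Br)
Why: Copper-catalysed conjugate addition accelerated by Me3SiCl delivers vinyl to C16 on the face of the seven-membered ring opposite the C10–C11–C12 bridge (sets C16), and kinetic C-protonation of silyl enol ether 20 from that same open face leaves the methallyl group on the bridge side, trans to vinyl (sets C4).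

**Step 9**
Reactants: 21 (4S,6S,10R,13S,15S,16S)-4-(2-methylallyl)-16-vinyl ketone; 22 3-chloroperoxybenzoic acid
Product: 23 (4S,6S,10R,13S,15S,16S)-4-[(2-methyloxiran-2-yl)methyl]-16-vinyl ketone (both epoxide epimers)
Conditions: mCPBA (1.1 equiv), NaHCO3, CH2Cl2, 0 °C
Reagents that add atoms: 3-chloroperoxybenzoic acid (OOC(=O)c1cccc(Cl)c1)
Why: Prilezhaev epoxidation, selective because the 1,1-disubstituted methallyl alkene is far more nucleophilic than the hindered monosubstituted vinyl group and the hindered ketone does not undergo Baeyer–Villiger oxidation at 0 °C; the new epoxide centre is removed in step 10.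

**Step 10**
Reactants: 23 (4S,6S,10R,13S,15S,16S)-4-[(2-methyloxiran-2-yl)methyl]-16-vinyl ketone; 24 water
Product: 25 (4S,6S,10R,13S,15S,16S)-4-(2-oxopropyl)-16-vinyl diketone
Conditions: H5IO6 (1.5 equiv), THF–H2O, 0 °C → rt
Reagents that add atoms: water (O)
Why: Periodic acid opens the epoxide with water at the tertiary carbon and cleaves the resulting 1,2-diol (Malaprade glycol cleavage) to the methyl ketone and formaldehyde, leaving the vinyl group and the C4 centre untouched.

**Step 11**
Reactants: 25 (4S,6S,10R,13S,15S,16S)-4-(2-oxopropyl)-16-vinyl diketone; 26 4,4,5,5-tetramethyl-2-vinyl-1,3,2-dioxaborolane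
Product: 27 (4S,6S,10R,13S,15S,16S)-16-[(E)-2-(4,4,5,5-tetramethyl-1,3,2-dioxaborolan-2-yl)vinyl]-4-(2-oxopropyl) diketone
Conditions: second-generation Hoveyda–Grubbs catalyst (10 mol %), 26 (4 equiv), CH2Cl2, 40 °C
Reagents that add atoms: 4,4,5,5-tetramethyl-2-vinyl-1,3,2-dioxaborolane (C=CB1OC(C)(C)C(C)(C)O1)
Why: Olefin cross-metathesis of the only terminal alkene with vinyl pinacolboronate, in which the bulky C16 substituent and the boryl group enforce the E-alkenylboronate.

**Step 12**
Reactants: 27 (E)-alkenyl pinacolboronate; 28 potassium hydrogen difluoride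
Product: 29 potassium (E)-alkenyltrifluoroborate [(4S,6S,10R,13S,15S,16S); C16–CH=CH–BF3K]
Conditions: KHF2 (aq., 4 equiv), MeOH, rt
Reagents that add atoms: potassium hydrogen difluoride ([K+].[F-].F)
Why: Ligand exchange at boron with bifluoride gives the trifluoroborate needed for the copper coupling, with alkene geometry and all stereocentres unchanged.

**Step 13**
Reactants: 29 potassium (E)-alkenyltrifluoroborate; 30 3-methylbut-2-enoic acid
Product: 31 vibsanin E
Conditions: 30 (2 equiv), Cu(OAc)2 (0.2 equiv), DMAP (0.4 equiv), 4 Å MS, O2 (1 atm), CH2Cl2, 35 °C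
Reagents that add atoms: 3-methylbut-2-enoic acid (CC(C)=CC(=O)O)
Why: Chan–Lam–Evans-type copper-catalysed oxidative C–O coupling of an alkenyltrifluoroborate with a carboxylic acid, which proceeds with retention at the alkenyl carbon and so gives the (E)-enol ester directly under conditions mild enough for the two ketones and the C4 centre.

**Compound list**

1 | 3-methylcyclohex-2-en-1-one | CC1=CC(=O)CCC1 | starting material
2 | 5-bromo-2-methylpent-2-ene | CC(C)=CCCBr | starting material
3 | (4-methylpent-3-en-1-yl)magnesium bromide (not isolated) | CC(C)=CCC[Mg]Br | intermediate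
4 | bromomagnesium (R)-3-methyl-3-(4-methylpent-3-en-1-yl)cyclohex-1-en-1-olate (not isolated) | CC(C)=CCC[C@@]1(C)CCCC(O[Mg]Br)=C1 | intermediate
5 | (R)-3-methyl-3-(4-methylpent-3-en-1-yl)cyclohexan-1-one | CC(C)=CCC[C@@]1(C)CCCC(=O)C1 | intermediate
6 | lithium (S)-5-methyl-5-(4-methylpent-3-en-1-yl)cyclohex-1-en-1-olate, kinetic enolate of 5 (not isolated) | CC(C)=CCC[C@@]1(C)CCC=C(O[Li])C1 | intermediate
7 | (S)-5-methyl-5-(4-methylpent-3-en-1-yl)cyclohex-2-en-1-one | CC(C)=CCC[C@@]1(C)CC=CC(=O)C1 | intermediate
8 | formaldehyde | C=O | starting material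
9 | (S)-2-(hydroxymethyl)-5-methyl-5-(4-methylpent-3-en-1-yl)cyclohex-2-en-1-one | CC(C)=CCC[C@@]1(C)CC=C(CO)C(=O)C1 | intermediate
10 | (6S,10R,13S,15S)-tricyclic ketone: cyclohexanone C5(=O)–C6–C15–C14–C13–C16, cyclohexane C10–C11–C12–C13–C14–C15 and 2,2-dimethyltetrahydropyran C6–C7–O8–C9–C10–C15; methyl on C13; H6, H15, H10 all cis | O=C1[C@@H]2COC(C)(C)[C@@H]3CC[C@@](C)(C[C@@H]32)C1 | intermediate
11 | chlorotrimethylsilane | C[Si](C)(C)Cl | starting material
12 | lithium C5=C16 enolate of 10 (not isolated) | [Li]OC1[C@@H]2COC(C)(C)[C@@H]3CC[C@@](C)(C[C@@H]32)C=1 | intermediate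
13 | (6S,10R,13S,15S)-C5=C16 trimethylsilyl enol ether of 10 | C[Si](C)(C)OC1[C@@H]2COC(C)(C)[C@@H]3CC[C@@](C)(C[C@@H]32)C=1 | intermediate
14 | bromoform | BrC(Br)Br | starting material
15 | dibromocyclopropane: CBr2 bridging C5(OSiMe3) and C16 of 13, cyclopropane diastereomers (not isolated) | C[Si](C)(C)OC14[C@@H]2COC(C)(C)[C@@H]3CC[C@@](C)(C[C@@H]32)C1C4(Br)Br | intermediate
16 | (6S,10R,13S,15S)-α-bromo enone: target tricycle (cycloheptenone C4–C5–C6–C15–C14–C13–C16) with C5=O, C4(Br)=C16H and no side chains | BrC1C(=O)[C@@H]2COC(C)(C)[C@@H]3CC[C@@](C)(C[C@@H]32)C=1 | intermediate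
17 | tributyl(2-methylallyl)stannane | CCCC[Sn](CCCC)(CCCC)CC(C)=C | starting material
18 | (6S,10R,13S,15S)-4-(2-methylallyl) enone: 16 with CH2C(CH3)=CH2 in place of Br | CC(=C)CC1C(=O)[C@@H]2COC(C)(C)[C@@H]3CC[C@@](C)(C[C@@H]32)C=1 | intermediate
19 | vinylmagnesium bromide | C=C[Mg]Br | starting material
20 | (6S,10R,13S,15S,16R)-16-vinyl C4=C5 trimethylsilyl enol ether, vinyl anti to the C10–C12 bridge (not isolated) | CC(=C)CC1=C(O[Si](C)(C)C)[C@@H]2COC(C)(C)[C@@H]3CC[C@@](C)(C[C@@H]32)[C@H]1C=C | intermediate
21 | (4S,6S,10R,13S,15S,16S)-4-(2-methylallyl)-16-vinyl tricyclic ketone, side chains trans | CC(=C)C[C@@H]1C(=O)[C@@H]2COC(C)(C)[C@@H]3CC[C@@](C)(C[C@@H]32)[C@H]1C=C | intermediate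
22 | 3-chloroperoxybenzoic acid | OOC(=O)c1cccc(Cl)c1 | starting material
23 | (4S,6S,10R,13S,15S,16S)-4-[(2-methyloxiran-2-yl)methyl]-16-vinyl tricyclic ketone, both epoxide epimers | CC1(CO1)C[C@@H]2C(=O)[C@@H]3COC(C)(C)[C@@H]4CC[C@@](C)(C[C@@H]43)[C@H]2C=C | intermediate
24 | water | O | starting material
25 | (4S,6S,10R,13S,15S,16S)-4-(2-oxopropyl)-16-vinyl tricyclic diketone | CC(=O)C[C@@H]1C(=O)[C@@H]2COC(C)(C)[C@@H]3CC[C@@](C)(C[C@@H]32)[C@H]1C=C | intermediate
26 | 4,4,5,5-tetramethyl-2-vinyl-1,3,2-dioxaborolane | C=CB1OC(C)(C)C(C)(C)O1 | starting material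
27 | (4S,6S,10R,13S,15S,16S)-16-[(E)-2-(pinacolboryl)vinyl]-4-(2-oxopropyl) tricyclic diketone | CC(=O)C[C@@H]1C(=O)[C@@H]2COC(C)(C)[C@@H]3CC[C@@](C)(C[C@@H]32)[C@H]1/C=C/B4OC(C)(C)C(C)(C)O4 | intermediate
28 | potassium hydrogen difluoride | [K+].[F-].F | starting material
29 | potassium (E)-alkenyltrifluoroborate of the (4S,6S,10R,13S,15S,16S) diketone | CC(=O)C[C@@H]1C(=O)[C@@H]2COC(C)(C)[C@@H]3CC[C@@](C)(C[C@@H]32)[C@H]1/C=C/[B-](F)(F)F.[K+] | intermediate
30 | 3-methylbut-2-enoic acid | CC(C)=CC(=O)O | starting material
31 | vibsanin E | CC(=O)C[C@@H]1C(=O)[C@@H]2COC(C)(C)[C@@H]3CC[C@@](C)(C[C@@H]32)[C@H]1/C=C/OC(=O)C=C(C)C | target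

**Totals**

Total step count: 13. Longest linear sequence: 13 steps (1 → 31); every other component is bought.

**Steps most likely to fail**

Step 8 (vinyl addition to an α-substituted enone whose β-carbon sits next to a quaternary centre, then face-selective protonation). The fallback sets out from 18. Hosomi–Sakurai allylation (allyltrimethylsilane, TiCl4, CH2Cl2, −78 °C, aqueous quench), which tolerates far more hindered enones than copper reagents and should follow the same exo attack and exo protonation, gives the C16-allyl C4-methallyl ketone F7. Ozonolysis of both alkenes (O3, CH2Cl2–MeOH, −78 °C; Me2S) gives the keto aldehyde F8 (C16–CH2–CHO and the C4 acetonyl group in one operation). O-Acylation of the aldehyde enol with 3-methylbut-2-enoic anhydride F9 (made from acid 30 and DCC; Et3N, DMAP) gives the enol ester as an E/Z mixture, from which the E isomer is separated. This comes back to the route at 31 and bypasses steps 9–13, at the price of losing the stereospecific enol ester formation.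

Step 4 (the cascade could give carbonyl-ene (1,2) products or eliminate instead of closing the pyran). The fallback sets out from 9. Dess–Martin periodinane oxidation gives the 2-formyl enone F1. Its only s-cis oxadiene (O=C7–C6=C15, the ring ketone being locked s-trans) undergoes a thermal intramolecular inverse-demand hetero-Diels–Alder reaction with the trisubstituted alkene to give the tricyclic β-alkoxy enone F2. Hydrogenation of the enol ether double bond (H2, Pd/C, EtOAc), with C6 settling to the cis fusion, comes back to the route at 10.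

Step 6 (carbene addition to a hindered bridged enol ether and clean opening of the adduct). The fallback sets out from 13. Simmons–Smith cyclopropanation (Et2Zn, CH2I2) gives the siloxycyclopropane F3. FeCl3 in DMF opens it oxidatively to the β-chloro ketone F4 (Saegusa–Ito ring expansion), and NaOAc in MeOH eliminates HCl to the parent enone F5. Iodine and pyridine give the α-iodo enone F6, which takes the place of 16 in the Stille coupling with 17 and so comes back to the route at 18.

**Further compounds**

F1 | step 4 | (S)-4-methyl-4-(4-methylpent-3-en-1-yl)-6-oxocyclohex-1-ene-1-carbaldehyde | CC(C)=CCC[C@@]1(C)CC=C(C=O)C(=O)C1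
F2 | step 4 | tricyclic β-alkoxy enone: 10 with a C6=C7 double bond (O8–C7H=C6–C5=O) | O=C1C2=COC(C)(C)[C@@H]3CC[C@@](C)(C[C@@H]32)C1
F3 | step 6 | siloxycyclopropane: CH2 bridging C5(OSiMe3) and C16 of 13 | C[Si](C)(C)OC14[C@@H]2COC(C)(C)[C@@H]3CC[C@@](C)(C[C@@H]32)C1C4
F4 | step 6 | ring-expanded β-chloro ketone: C5(=O)–C4H2–C16H(Cl) | C1C(=O)[C@@H]2COC(C)(C)[C@@H]3CC[C@@](C)(C[C@@H]32)C1Cl
F5 | step 6 | parent tricyclic enone: 16 with H in place of Br | C1C(=O)[C@@H]2COC(C)(C)[C@@H]3CC[C@@](C)(C[C@@H]32)C=1
F6 | step 6 | α-iodo enone: 16 with I in place of Br | IC1C(=O)[C@@H]2COC(C)(C)[C@@H]3CC[C@@](C)(C[C@@H]32)C=1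
F7 | step 8 | 16-allyl-4-(2-methylallyl) tricyclic ketone, side chains trans as in 21 | CC(=C)C[C@@H]1C(=O)[C@@H]2COC(C)(C)[C@@H]3CC[C@@](C)(C[C@@H]32)[C@H]1CC=C
F8 | step 8 | keto aldehyde: 16-(2-oxoethyl)-4-(2-oxopropyl) tricyclic ketone | CC(=O)C[C@@H]1C(=O)[C@@H]2COC(C)(C)[C@@H]3CC[C@@](C)(C[C@@H]32)[C@H]1CC=O
F9 | step 8 | 3-methylbut-2-enoic anhydride | CC(C)=CC(=O)OC(=O)C=C(C)C
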